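The rate constants belong to no real substance, and the outcome is calculated.

If G were to remain in this flask at the end, the charges would have to show it, so we turn the question round and ask what their balance would then look like.

G 0.80 M; L 1.00 equiv (in portions, 2); X 0.0400 M; D 0.1 mol%; time 20 min; the portions of L follow each other after 2.0 s, the first at the start

1. which holds at 20 min: what has brought the reaction to rest, or that it has not come to rest (no working catalyst is left / L has run out first / forward and back rates have come level / it is still moving / all of G has reacted)
2. conversion of G at 20 min
3. amount of J at 20 min, in percent of the G charged
4. amount of E.X at 20 min, in percent of the G charged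

    G + D ⇌ D + E (K1 = 4.28, k1 = 205 M⁻¹ s⁻¹)
    D + E ⇌ D.E (K2 = 11.8 M⁻¹, k2 = 111 M⁻¹ s⁻¹)
    L + D.E → D + J (k3 = 24.3 M⁻¹ s⁻¹)
    E + X → E.X (k4 = 0.120 M⁻¹ s⁻¹)

G passes reversibly into E on D. E bound as D.E is turned by L into J, while free E meets X and gives E.X. A G therefore leaves the pool of G and E by using up one L or one X. The L and X charged together come to 105% of the G charged, and this figure is what we call the cover. For G and E to stay in the flask at rest, the cover would have to lie below 100%. This flask stands 5 percentage points above that line, so G is the limiting reagent, with L and X counted together.

Time should not stand in the way. The half-life of G by its forward step alone, 0.070 min, and that of E against X as charged, 2.4 min, are both shorter than the 20 min allowed. For this flask we therefore expect the end state all of G has reacted, with conversion 100%, E.X at 5.00% and J at 95.0%.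

The forecast gives all of G has reacted, conversion >99.9%, J 94.99% and E.X 5%, “with L slightly in excess”. The simulation of this flask gives all of G has reacted, conversion >99.9%, J 95.0% and E.X 4.98%.

The falling level of X is one reason, though not the main one, why J reaches 95.0% in this flask: 0.48% of the X charge remains there, and with X held at its charged level J comes to 81.4%. The cover also gives the L left over: 5.00% of the G charged, which at 1.00 equiv is the 5.0% of its charge still there. In the neighbour with 0.600 equiv of L the cover is 65.0%, so we expect J at 60.0% and 35.0% of the G charged remaining as G or E. That neighbour holds J 60.0%, G 6.62%, E 28.3% and L 0%.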